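## Retrosynthetic overview

1. I avoid the usual plan (aryl–benzofuran coupling or benzofuran annulation, then late prenylation). The benzofuran is bought intact and the pentasubstituted resorcinol ring is built de novo.
2. Target 10 ⇒ bis-silyl ether 9 ⇒ 1-(ethoxyethynyl)cyclobutenyl silyl ether 8. The key step is a retro-ene (–C2H4) / 4π-opening / 6π-closure cascade through a 3-siloxydienylketene.
3. 8 ⇒ cyclobutenone 7 + LiC≡COEt. 7 ⇒ 3-ethoxycyclobutenone 4 + 2-lithiobenzofuran, by 1,2-addition and carbonyl transposition.
4. 4 ⇒ two molecules of ynol ether 3, by retro-ene to prenylketene and [2+2]. 3 ⇒ ethoxyacetylene + prenyl bromide.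
5. Ring order: cyclobutenone (step 2), then ring expansion to the resorcinol (step 6). All six arene carbons come from three ethoxyacetylene units, so the 2',6'-diprenyl pattern is fixed by connectivity.

Assumption: the target has no stereocentre and no stereogenic axis, because the aryl ring is symmetric about the biaryl bond. It is therefore achiral and there is no enantiomer to select. The sp3 centres in 4, 7 and 8 are racemic and are erased on aromatisation. Benzofuran-6-ol is taken as a catalogue building block.

## Route

**Step 1**
Reactants: 1 ethoxyacetylene; 2 prenyl bromide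
Product: 3, 1-ethoxy-5-methylhex-4-en-1-yne
Conditions: n-BuLi, THF, –78 °C; DMPU, then 2, –78 → 0 °C
Reagents that add atoms: none beyond the reactants (2, prenyl bromide, CC(C)=CCBr, supplies the C5H9 unit)
Why: This is an SN2 alkylation of a lithium alkoxyacetylide, in which the unhindered acetylide attacks the CH2 terminus of the reactive primary allylic bromide to give the linear prenyl product, with no stereocentre formed.

**Step 2**
Reactants: 3 (2 equiv)
Product: 4, (±)-3-ethoxy-2,4-bis(3-methylbut-2-en-1-yl)cyclobut-2-en-1-one (+ ethylene)
Conditions: PhMe (1 M), BHT (cat.), pressure vessel, 120 °C, 4–6 h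
Reagents that add atoms: none
Why: In this thermal ynol-ether self-condensation, half of 3 loses ethylene by retro-ene to give prenylketene, which the remaining nucleophilic ynol ether traps in a regiospecific ketene–alkyne [2+2] (alkyne β-carbon to ketene C=O), and the racemic C4 centre is destroyed in step 6.

**Step 3**
Reactants: 5 benzofuran-6-ol
Product: 6, (1-benzofuran-6-yloxy)triisopropylsilane
Conditions: TIPSCl, imidazole, DMF, rt
Reagents that add atoms: TIPSCl, CC(C)[Si](Cl)(C(C)C)C(C)C
Why: Standard phenol silylation gives a bulky TIPS ether that tolerates n-BuLi, dilute acid and 140 °C and is removed by fluoride at the end.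

**Step 4**
Reactants: 6; 4
Product: 7, (±)-2,4-bis(3-methylbut-2-en-1-yl)-3-{6-[(triisopropylsilyl)oxy]-1-benzofuran-2-yl}cyclobut-2-en-1-one
Conditions: 6, n-BuLi, THF, –78 → –20 °C; 4, –78 °C; then 1 M HCl, THF, 0 °C, 20 min
Reagents that add atoms: water, O (supplies the new carbonyl oxygen; EtOH and the original carbonyl oxygen are lost)
Why: C2-lithiation of the benzofuran at its most acidic C–H is followed by 1,2-addition to the vinylogous ester (enolisation would give an antiaromatic cyclobutadienolate), and a Stork–Danheiser-type acid transposition through the ethoxy-stabilised cyclobutenyl cation places the aryl at C3 between the two prenyl-bearing carbons.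

**Step 5**
Reactants: 1 ethoxyacetylene; 7
Product: 8, {[1-(ethoxyethynyl)-2,4-bis(3-methylbut-2-en-1-yl)-3-{6-[(triisopropylsilyl)oxy]-1-benzofuran-2-yl}cyclobut-2-en-1-yl]oxy}triethylsilane (racemic C1/C4 diastereomer mixture, major isomer with alkynyl trans to the C4 prenyl)
Conditions: 1, n-BuLi, THF, –78 °C; 7, –78 °C, 1 h; TESCl, DMPU, –78 → –20 °C; NaHCO3 work-up, Et3N-deactivated SiO2
Reagents that add atoms: TESCl, CC[Si](Cl)(CC)CC
Why: 1,2-Addition of lithium ethoxyacetylide to the strained C=O (the first stage of the Arens–van Dorp reaction) is followed by in situ O-silylation, which blocks Meyer–Schuster rearrangement and later β-lactone formation, and the diastereomer ratio does not matter because both sp3 carbons become arene carbons.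

**Step 6 (key step)**
Reactants: 8
Product: 9, 2,4-bis(3-methylbut-2-en-1-yl)-5-[(triethylsilyl)oxy]-3-{6-[(triisopropylsilyl)oxy]-1-benzofuran-2-yl}phenol (+ ethylene)
Conditions: degassed o-xylene (0.01 M), BHT (cat.), base-washed sealed tube, 140 °C, 3 h
Reagents that add atoms: none
Why: Proposed new method: conrotatory 4π-opening of the cyclobutene (the OTES donor rotates outward, so the alkynyl group goes inward toward C4, as in Moore/Liebeskind cyclobutenone rearrangements) and retro-ene loss of ethylene from the ethoxyalkyne (as in step 2) give the dienylketene O=C=CH–C(OTES)=C(prenyl)–C(Ar)=CH(prenyl), which undergoes fast 6π-electrocyclisation and tautomerisation to the resorcinol monosilyl ether; the closest known reaction is the Danheiser cyclobutenone/ynol ether benzannulation, which passes through the same type of 3-oxy-dienylketene, and the difference here is that no O-alkyl group remains to be cleaved next to acid-sensitive prenyl groups.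

**Step 7**
Reactants: 9
Product: 10, mulberrofuran V, 5-(6-hydroxy-1-benzofuran-2-yl)-4,6-bis(3-methylbut-2-en-1-yl)benzene-1,3-diol
Conditions: TBAF, AcOH (1:1, 2.5 equiv each), THF, 0 °C → rt
Reagents that add atoms: none
Why: Buffered fluoride desilylation removes both aryl silyl ethers without acid, so the ortho-prenylphenols do not cyclise to chromans.

## Compound list

| No. | Name | SMILES | Role |
|---|---|---|---|
| 1 | ethoxyacetylene | CCOC#C | starting material |
| 2 | prenyl bromide | CC(C)=CCBr | starting material |
| 3 | 1-ethoxy-5-methylhex-4-en-1-yne | CCOC#CCC=C(C)C | intermediate |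
| 4 | (±)-3-ethoxy-2,4-diprenylcyclobut-2-en-1-one | CCOC1=C(CC=C(C)C)C(=O)C1CC=C(C)C | intermediate |
| 5 | benzofuran-6-ol | Oc1ccc2ccoc2c1 | starting material |
| 6 | 6-(triisopropylsilyloxy)benzofuran | CC(C)[Si](Oc1ccc2ccoc2c1)(C(C)C)C(C)C | intermediate |
| 7 | (±)-3-(6-TIPSO-benzofuran-2-yl)-2,4-diprenylcyclobut-2-en-1-one | O=C1C(CC=C(C)C)=C(c2cc3ccc(O[Si](C(C)C)(C(C)C)C(C)C)cc3o2)C1CC=C(C)C | intermediate |
| 8 | 1-(ethoxyethynyl)-1-TESO-3-(6-TIPSO-benzofuran-2-yl)-2,4-diprenylcyclobut-2-ene (racemic diastereomer mixture) | CCOC#CC1(O[Si](CC)(CC)CC)C(CC=C(C)C)=C(c2cc3ccc(O[Si](C(C)C)(C(C)C)C(C)C)cc3o2)C1CC=C(C)C | intermediate |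
| 9 | mulberrofuran V 3'-O-TES, 6-O-TIPS bis-ether | CC(C)=CCc1c(O)cc(O[Si](CC)(CC)CC)c(CC=C(C)C)c1-c1cc2ccc(O[Si](C(C)C)(C(C)C)C(C)C)cc2o1 | intermediate |
| 10 | mulberrofuran V (achiral) | CC(C)=CCc1c(O)cc(O)c(CC=C(C)C)c1-c1cc2ccc(O)cc2o1 | target |

## Summary

Total steps: 7. Longest linear sequence: 6 (steps 1 → 2 → 4 → 5 → 6 → 7).

Steps most likely to fail, each with a fallback that changes the approach:

1. **Step 6 (cascade).** The main risks are that the major diastereomer of 8 must open with both the alkynyl and the C4 prenyl rotating inward, and that the ketene could be intercepted intermolecularly. Fallback: drop the tethered ketene and run the classical intermolecular Danheiser benzannulation. Cyclobutenone 7 is heated so that it opens to its vinylketene, in the presence of a separately prepared siloxyacetylene (TIPSO–C≡CH). This gives the TIPS analogue of 9, and TBAF then gives 10.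
2. **Step 5 (acid-labile, hindered adduct).** The risks are Meyer–Schuster rearrangement and incomplete silylation. Fallback: deliver the last C2 unit as an acetate enolate.
   - LiCH2CO2t-Bu is added to 7.
   - The alkoxide undergoes oxyanion-accelerated 4π-opening to the β-keto ester t-BuO2CCH2C(O)C(prenyl)=C(Ar)CH2-prenyl.
   - Thermolysis expels t-BuOH to give the acylketene and its dienol-ketene tautomer, and 6π-closure gives the free resorcinol directly.
3. **Step 2 (thermal self-condensation).** The risks are ketene dimerisation and over-annulation of 4 with 3. Fallback: a crossed [2+2] at 0–25 °C, with prenylketene generated independently from 5-methylhex-4-enoyl chloride and Et3N in the presence of 3. This separates ketene formation from the 120 °C retro-ene.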